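**Retrosynthetic overview**
- 3-Hydroxyglabrol is taken back to its ring B triisopropylsilyl ether, so the last step is one buffered desilylation.
- The route rests on ring A being an acylresorcinol: C4a carries the C4 ketone, C8a and C7 carry oxygen, C8 between them carries the prenyl group, and the C8a oxygen is O1 of ring C, bonded to benzylic C2. Rings A and C are therefore cut together, at C4a–C5 and at O1–C2, to one open trans-epoxy 1,3,5-tricarbonyl chain whose C5 end is at the aldehyde oxidation level.
- The chain comes from C4–C4a acylation of the dianion of a 4-prenyl-1-methoxyhex-1-ene-3,5-dione (from 4-methoxybut-3-en-2-one, acetyl chloride and prenyl bromide) with a (2R,3S)-glycidic N-methoxy-N-methylamide.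
- The glycidic amide comes from 4-hydroxybenzaldehyde by ortho-prenylation, silylation, Horner–Wadsworth–Emmons olefination and catalytic asymmetric nucleophilic epoxidation, which sets C3 directly and C2 through a later inversion.
- Ring order: ring B is bought; ring A, then ring C, are both closed in one flask.

Key step: step 8

Assumption: the free 3,5,7-trioxo aldehyde is not a storable compound (its formyl end is the most acidic site and the neutral chain folds as soon as it is made), so C5 is carried as the methyl ether of its enol; the chain is used as a mixture of epimers at the prenyl-bearing carbon and of enol tautomers, which is of no consequence because that carbon becomes aromatic C8.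

**Route**

Step 1
Reactants: 1 4-hydroxybenzaldehyde; 2 prenyl bromide (1-bromo-3-methylbut-2-ene)
Product: 3 4-hydroxy-3-(3-methylbut-2-enyl)benzaldehyde
Conditions: KOH (10% aq), rt; acidify to pH 5; chromatography
Reagents that add atoms: none
Why: Ortho C-alkylation of the phenoxide in water, where the hydrogen-bonded oxygen is shielded, the para position is blocked by the formyl group and the ortho carbon attacks the allylic bromide by SN2; the O-prenyl ether formed alongside is removed by chromatography.

Step 2
Reactants: 3 4-hydroxy-3-(3-methylbut-2-enyl)benzaldehyde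
Product: 4 3-(3-methylbut-2-enyl)-4-(triisopropylsilyloxy)benzaldehyde
Conditions: iPr3SiCl, imidazole, DMF, rt
Reagents that add atoms: triisopropylsilyl chloride, CC(C)[Si](Cl)(C(C)C)C(C)C
Why: Imidazole-promoted silylation of the phenol; the bulky triisopropylsilyl ether is chosen to survive the amide bases, the peroxide and the amidine base of the later steps.

Step 3
Reactants: 4 3-(3-methylbut-2-enyl)-4-(triisopropylsilyloxy)benzaldehyde; 5 diethyl [2-(methoxy(methyl)amino)-2-oxoethyl]phosphonate
Product: 6 (E)-N-methoxy-N-methyl-3-[3-(3-methylbut-2-enyl)-4-(triisopropylsilyloxy)phenyl]prop-2-enamide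
Conditions: NaH, THF, 0 °C to rt
Reagents that add atoms: none
Why: Horner–Wadsworth–Emmons olefination with a stabilized phosphonate carbanion, which should give the E-alkene through the favoured anti-oxaphosphetane.

Step 4
Reactants: 6 (E)-N-methoxy-N-methyl-3-[3-(3-methylbut-2-enyl)-4-(triisopropylsilyloxy)phenyl]prop-2-enamide
Product: 7 (2R,3S)-N-methoxy-N-methyl-3-[3-(3-methylbut-2-enyl)-4-(triisopropylsilyloxy)phenyl]oxirane-2-carboxamide
Conditions: Sm(OiPr)3 (10 mol %), (S)-BINOL (10 mol %), Ph3As=O (10 mol %), tBuOOH (1.5 equiv, decane), 4 Å molecular sieves, THF, rt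
Reagents that add atoms: tert-butyl hydroperoxide, CC(C)(C)OO
Why: Catalytic asymmetric nucleophilic epoxidation of an unsaturated amide (samarium binaphthoxide-bound tert-butyl peroxide adds in conjugate fashion and closes the ring, a Weitz–Scheffer-type process) leaves the electron-rich prenyl alkene alone, and the (S)-BINOL complex is expected by analogy with enone and amide substrates to give the (2R,3S)-oxirane, which sets C3 of the target (R) and the benzylic centre (S) that is inverted in step 8; the sense is to be confirmed on the first batch, the (R)-ligand being at hand if it proves opposite.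

Step 5
Reactants: 8 (E)-4-methoxybut-3-en-2-one; 9 acetyl chloride
Product: 10 (E)-1-methoxyhex-1-ene-3,5-dione
Conditions: 8 (2.0 equiv), LiN(SiMe3)2 (2.0 equiv), THF, −78 °C; 9 (1.0 equiv), −78 °C; AcOH, −78 °C to rt
Reagents that add atoms: none
Why: Claisen-type C-acylation of the kinetic lithium enolate of the methyl ketone by the acid chloride, in which the second equivalent of enolate takes up the acidic proton of the diketone as it forms and the mild acetic acid quench avoids acid-induced closure to the 4-pyranone.

Step 6
Reactants: 10 (E)-1-methoxyhex-1-ene-3,5-dione; 2 prenyl bromide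
Product: 11 (E)-1-methoxy-4-(3-methylbut-2-enyl)hex-1-ene-3,5-dione (racemic)
Conditions: K2CO3, acetone, rt to 40 °C
Reagents that add atoms: none
Why: C-alkylation of the 1,3-diketone potassium enolate by the allylic bromide (SN2) at the carbon between the two carbonyl groups; the new centre is formed racemic and disappears later when it becomes aromatic C8.

Step 7
Reactants: 11 (E)-1-methoxy-4-(3-methylbut-2-enyl)hex-1-ene-3,5-dione; 7 (2R,3S)-glycidic N-methoxy-N-methylamide
Product: 12 (E)-7-methoxy-4-(3-methylbut-2-enyl)-1-{(2R,3S)-3-[3-(3-methylbut-2-enyl)-4-(triisopropylsilyloxy)phenyl]oxiran-2-yl}hept-6-ene-1,3,5-trione (C4 epimers, enolized; chain C1, C2, C3, C4, C5, C6, C7 = flavanone C4, C4a, C8a, C8, C7, C6, C5)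
Conditions: 11 (1.5 equiv), LiN(iPr)2 (3.1 equiv), THF, −78 to −30 °C; 7 (1.0 equiv), −78 to −40 °C; AcOH, −78 °C; rapid chromatography on neutral silica
Reagents that add atoms: none
Why: Acylation of a 1,3-diketone dianion at its terminal, methyl-derived carbon by the N-methoxy-N-methylamide (Weinreb ketone synthesis), in which the less stabilized carbanion terminus reacts, the chelated tetrahedral adduct stops over-addition, and neither oxirane bond is touched so that both centres of 7 are carried over.

Step 8
Reactants: 12 trans-epoxy trioxo chain with C5 as methyl enol ether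
Product: 14 4'-O-triisopropylsilyl-3-hydroxyglabrol, via epoxy resorcinyl ketone 13 (not isolated)
Conditions: DBU (2.5 equiv), degassed MeCN, Ar, 0 °C to rt; quench into pH 5 citrate buffer as soon as 13 is consumed
Reagents that add atoms: none
Why: Proposed new method: DBU removes a C4a proton of the C4/C8a diketone, the carbanion adds to C5 of the methoxyenone (6-(enolexo)-endo-trig), methoxide is lost and the cyclohexenedione tautomerizes to the 2,4-dihydroxyaryl epoxy ketone 13, whose C8a phenoxide then opens the oxirane at benzylic C2 (6-endo-tet) to close ring C. The closest known reaction types are the base-mediated aldol aromatization of 3,5,7-tricarbonyl chains to acylresorcinols, the addition–elimination of 1,3-dicarbonyl carbanions to 3-alkoxyenones, and the cyclization of 2'-hydroxychalcone epoxides to trans-dihydroflavonols (the Algar–Flynn–Oyamada manifold); running them in one flask on an open chain is new. C3 keeps the R configuration set in step 4 because none of its bonds is broken, and C2 becomes R by backside attack with inversion at the S benzylic carbon, which gives the 2,3-trans ring; should the opening gain carbocation character, the trans diequatorial product is still the favoured one. The step needs C-attack and not O-attack on C5 (O-attack would give a 4-pyranone) and benzylic 6-endo opening and not 5-exo opening; the soft doubly stabilized C4a carbanion, the irreversible aromatization, the unsubstituted C5 position next to the ketone and the para-silyloxyaryl-stabilized benzylic carbon should secure this. The vinylic C6 cannot enolize, so the alternative fold of C6 onto the C4 ketone is shut off, and the short contact with a non-nucleophilic base at low temperature protects the C3 centre and the silyl ether.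

Step 9
Reactants: 14 4'-O-triisopropylsilyl-3-hydroxyglabrol
Product: 15 3-hydroxyglabrol
Conditions: Bu4NF (1.2 equiv), AcOH (1.5 equiv), THF, 0 °C
Reagents that add atoms: none
Why: Fluoride-induced cleavage of the aryl silyl ether, with the acetic acid buffer keeping the medium non-basic so that the C3 centre alpha to the ketone and the 2,3-trans ring C are not disturbed.

**Compound list**
1 | 4-hydroxybenzaldehyde | O=Cc1ccc(O)cc1 | starting material
2 | prenyl bromide (1-bromo-3-methylbut-2-ene) | CC(C)=CCBr | starting material
3 | 4-hydroxy-3-(3-methylbut-2-enyl)benzaldehyde | CC(C)=CCc1cc(C=O)ccc1O | intermediate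
4 | 3-(3-methylbut-2-enyl)-4-(triisopropylsilyloxy)benzaldehyde | CC(C)=CCc1cc(C=O)ccc1O[Si](C(C)C)(C(C)C)C(C)C | intermediate
5 | diethyl [2-(methoxy(methyl)amino)-2-oxoethyl]phosphonate | CCOP(=O)(CC(=O)N(C)OC)OCC | starting material
6 | (E)-N-methoxy-N-methyl-3-[3-(3-methylbut-2-enyl)-4-(triisopropylsilyloxy)phenyl]prop-2-enamide | CC(C)=CCc1cc(/C=C/C(=O)N(C)OC)ccc1O[Si](C(C)C)(C(C)C)C(C)C | intermediate
7 | (2R,3S)-N-methoxy-N-methyl-3-[3-(3-methylbut-2-enyl)-4-(triisopropylsilyloxy)phenyl]oxirane-2-carboxamide (trans) | CC(C)=CCc1cc([C@@H]2O[C@H]2C(=O)N(C)OC)ccc1O[Si](C(C)C)(C(C)C)C(C)C | intermediate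
8 | (E)-4-methoxybut-3-en-2-one | CO/C=C/C(C)=O | starting material
9 | acetyl chloride | CC(=O)Cl | starting material
10 | (E)-1-methoxyhex-1-ene-3,5-dione (largely enolized) | CO/C=C/C(=O)CC(C)=O | intermediate
11 | (E)-1-methoxy-4-(3-methylbut-2-enyl)hex-1-ene-3,5-dione (racemic) | CO/C=C/C(=O)C(CC=C(C)C)C(C)=O | intermediate
12 | (E)-7-methoxy-4-(3-methylbut-2-enyl)-1-{(2R,3S)-3-[3-(3-methylbut-2-enyl)-4-(triisopropylsilyloxy)phenyl]oxiran-2-yl}hept-6-ene-1,3,5-trione (C4 epimers, enolized) | CC(C)=CCc1cc([C@@H]2O[C@H]2C(=O)CC(=O)C(CC=C(C)C)C(=O)/C=C/OC)ccc1O[Si](C(C)C)(C(C)C)C(C)C | intermediate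
13 | [2,4-dihydroxy-3-(3-methylbut-2-enyl)phenyl]{(2R,3S)-3-[3-(3-methylbut-2-enyl)-4-(triisopropylsilyloxy)phenyl]oxiran-2-yl}methanone | CC(C)=CCc1cc([C@@H]2O[C@H]2C(=O)c2ccc(O)c(CC=C(C)C)c2O)ccc1O[Si](C(C)C)(C(C)C)C(C)C | intermediate
14 | (2R,3R)-3,7-dihydroxy-8-(3-methylbut-2-enyl)-2-[3-(3-methylbut-2-enyl)-4-(triisopropylsilyloxy)phenyl]-2,3-dihydrochromen-4-one (4'-O-triisopropylsilyl-3-hydroxyglabrol) | CC(C)=CCc1cc([C@H]2Oc3c(ccc(O)c3CC=C(C)C)C(=O)[C@@H]2O)ccc1O[Si](C(C)C)(C(C)C)C(C)C | intermediate
15 | (2R,3R)-3,7-dihydroxy-2-[4-hydroxy-3-(3-methylbut-2-enyl)phenyl]-8-(3-methylbut-2-enyl)-2,3-dihydrochromen-4-one (3-hydroxyglabrol) | CC(C)=CCc1cc([C@H]2Oc3c(ccc(O)c3CC=C(C)C)C(=O)[C@@H]2O)ccc1O | target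

**Step count**
Total: 9 steps. Longest linear sequence: 7 steps (steps 1, 2, 3, 4, 7, 8, 9).

**Steps most likely to fail**

Step 8 (Proposed new method). The enolate oxygen may close onto C5 to give a 4-pyranone faster than the carbanion closes ring A, the oxirane may open in the 5-exo sense, or C3 may epimerize under the base. The fallback uses known chemistry: ring A is taken from a preformed acylresorcinol and only ring C is closed. It sets out from compound 3 and from commercial 2,4-dihydroxyacetophenone and comes back to the route at compound 15. C-prenylation of 2,4-dihydroxyacetophenone with 2 (KOH, water) should give 1-[2,4-dihydroxy-3-(3-methylbut-2-enyl)phenyl]ethanone F1. F1 is protected (MeOCH2Cl, NaH, DMF) as 1-[2,4-bis(methoxymethoxy)-3-(3-methylbut-2-enyl)phenyl]ethanone F2. Compound 3 is protected in the same way (MeOCH2Cl, iPr2NEt) as 4-(methoxymethoxy)-3-(3-methylbut-2-enyl)benzaldehyde F3. Claisen–Schmidt condensation of F2 with F3 (KOH, EtOH) should give the tris(methoxymethyl) (E)-chalcone F4. Juliá–Colonna epoxidation (poly-L-leucine, urea–H2O2, DBU, THF) is expected to give the (2R,3S)-epoxy ketone F5. HCl in MeOH then removes the three acetals, and the freed 2'-phenol opens the oxirane at the benzylic carbon to give 15 directly.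

Step 7. Acyl transfer to the amide may be slow at the temperature at which the dianion is stable, so that cyclization of the dianion onto its own methoxyenone, proton transfer, or opening of the oxirane by the amide base could compete. The fallback replaces the acylation by an aldol addition and an oxidation; it sets out from compounds 7 and 11 and comes back at compound 12. Reduction of 7 (iBu2AlH, THF, −78 °C) should give the (2R,3S)-3-aryloxirane-2-carbaldehyde F6. The dianion of 11 is expected to add to F6 within minutes at −78 °C to give the hydroxy diketone F7 (carbinol and C4 epimers). Dess–Martin periodinane (NaHCO3, CH2Cl2) then oxidizes the carbinol of F7 to the ketone, which is 12.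

Step 4. The electron-rich, para-oxygenated cinnamoyl amide may be converted slowly, the enantiofacial selectivity may be poor, or the Lewis-acidic lanthanide may open the labile benzylic oxirane. The fallback is a Darzens condensation followed by enzymatic resolution, as practised on the 4-methoxyphenyl analogue; it sets out from compound 4 and comes back at compound 7. Condensation of 4 with methyl chloroacetate (NaN(SiMe3)2, THF, −78 °C to rt) should give the racemic trans methyl glycidate F8 after removal of the cis isomer. Lipase-catalysed hydrolysis in a two-phase system is expected to consume the (2S,3R)-ester and leave the methyl (2R,3S)-glycidate F9. Aminolysis of F9 (MeNH(OMe)·HCl, iPrMgCl, THF, −20 °C) then gives 7.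

**Further compounds**
F1 | step 8 | 1-[2,4-dihydroxy-3-(3-methylbut-2-enyl)phenyl]ethanone | CC(=O)c1ccc(O)c(CC=C(C)C)c1O
F2 | step 8 | 1-[2,4-bis(methoxymethoxy)-3-(3-methylbut-2-enyl)phenyl]ethanone | CC(=O)c1ccc(OCOC)c(CC=C(C)C)c1OCOC
F3 | step 8 | 4-(methoxymethoxy)-3-(3-methylbut-2-enyl)benzaldehyde | CC(C)=CCc1cc(C=O)ccc1OCOC
F4 | step 8 | (E)-1-[2,4-bis(methoxymethoxy)-3-(3-methylbut-2-enyl)phenyl]-3-[4-(methoxymethoxy)-3-(3-methylbut-2-enyl)phenyl]prop-2-en-1-one | CC(C)=CCc1cc(/C=C/C(=O)c2ccc(OCOC)c(CC=C(C)C)c2OCOC)ccc1OCOC
F5 | step 8 | [2,4-bis(methoxymethoxy)-3-(3-methylbut-2-enyl)phenyl]{(2R,3S)-3-[4-(methoxymethoxy)-3-(3-methylbut-2-enyl)phenyl]oxiran-2-yl}methanone | CC(C)=CCc1cc([C@@H]2O[C@H]2C(=O)c2ccc(OCOC)c(CC=C(C)C)c2OCOC)ccc1OCOC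
F6 | step 7 | (2R,3S)-3-[3-(3-methylbut-2-enyl)-4-(triisopropylsilyloxy)phenyl]oxirane-2-carbaldehyde | CC(C)=CCc1cc([C@@H]2O[C@H]2C=O)ccc1O[Si](C(C)C)(C(C)C)C(C)C
F7 | step 7 | (E)-1-hydroxy-7-methoxy-4-(3-methylbut-2-enyl)-1-{3-[3-(3-methylbut-2-enyl)-4-(triisopropylsilyloxy)phenyl]oxiran-2-yl}hept-6-ene-3,5-dione (oxirane configured as in 7; carbinol and C4 epimers) | CC(C)=CCc1cc([C@@H]2O[C@H]2C(O)CC(=O)C(CC=C(C)C)C(=O)/C=C/OC)ccc1O[Si](C(C)C)(C(C)C)C(C)C
F8 | step 4 | methyl trans-3-[3-(3-methylbut-2-enyl)-4-(triisopropylsilyloxy)phenyl]oxirane-2-carboxylate (racemic, both enantiomers written) | CC(C)=CCc1cc([C@@H]2O[C@H]2C(=O)OC)ccc1O[Si](C(C)C)(C(C)C)C(C)C.CC(C)=CCc1cc([C@H]2O[C@@H]2C(=O)OC)ccc1O[Si](C(C)C)(C(C)C)C(C)C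
F9 | step 4 | methyl (2R,3S)-3-[3-(3-methylbut-2-enyl)-4-(triisopropylsilyloxy)phenyl]oxirane-2-carboxylate | CC(C)=CCc1cc([C@@H]2O[C@H]2C(=O)OC)ccc1O[Si](C(C)C)(C(C)C)C(C)C
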